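The readings are simulated with made-up constants; scatter was added.

The 61 % of target read at 4.00 min in the south run is a passing value, not a yield to copy onto this flask.

| flask | starting material | second substrate | gas | free catalyst | remark | time |
|---|---|---|---|---|---|---|
| south | 20 mM | 40 mM | 3.1 mM (held) | 0.14 mM | run made earlier |  |
| flask | 20 mM | 20.0 mM | 3.1 mM (held) | 0.14 mM |  | 40 min |

south run (percent of the starting material charged)

| time / min | target / % | starting material / % |
|---|---|---|
| 0.333 | 10 | 92 |
| 0.667 | 21 | 79 |
| 1.00 | 27 | 66 |
| 2.00 | 47 | 41 |
| 4.00 | 61 | 12 |

(each reading ± 1.5 percentage points)

- at the start none of the gas is in solution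

1. target at 40 min, in percent of the starting material charged
2. amount of target if the flask were left three thousand times as long, in percent of the starting material charged

The south balance falls short of the charge, and the gap grows. The missing share over c(target), the loss ratio, reads 0.443 at 4.00 min. It read 0.255 at 2.00 min, so it climbed 0.240 of a power of ten between the two readings. This flask holds half the second substrate of the south run, with the same starting material, gas and free catalyst. My own reckoning is a ceiling: if the ratio does not fall below the last reading, target stays under 69.3 %. Keep the gas held at 3.1 mM and sample at 40 min, not early.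

The forecast gives 53 % at 40 min and 54 % for the long wait, assuming of the second substrate that “the overreaction also consumes it”. Both values lie under my ceiling.

The flask gives 59.1 % at 40 min and 59.1 % after the long wait.

    starting material + free catalyst ⇌ catalyst intermediate A (K = 166 L mol⁻¹, k = 178 L mol⁻¹ s⁻¹)
    reagent + catalyst intermediate A → free catalyst + target (k = 10800 L mol⁻¹ s⁻¹)
    second substrate + free catalyst ⇌ catalyst intermediate B (K = 38.0 L mol⁻¹, k = 1190 L mol⁻¹ s⁻¹)
    reagent + catalyst intermediate B → free catalyst + second product (k = 1270 L mol⁻¹ s⁻¹)
    target ⇌ isomer of the product (K = 0.692, k = 0.00548 s⁻¹)
    gas ⇌ reagent, rate k6*(csat - [reagent]) (kL = 0.0637 s⁻¹)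

Target and isomer of the product relax with a half-life of 0.862 min, short against 40 min, which is thermodynamic control of the split. In this flask the missing share stands as 40.9 % of isomer of the product. The loss ratio therefore ends at 0.692, which is 0.194 of a power of ten above the south reading. The neighbouring flask, with 5.0 mM of second substrate, ends at a ratio of 0.692, with target at 59.1 %.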